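## Retrosynthetic overview

1. The C–Br bond is made last by invertive bromination of the (1S)-alcohol 22. The hexenyl chain and that carbinol come from a Felkin-controlled Hosomi–Sakurai addition of 3-(trimethylsilyl)pent-1-ene 21 to the C5 aldehyde 16.
2. The (E)-enyne comes from a C2 allyl group by cross-metathesis with crotonaldehyde and Colvin homologation. The allyl group and the free 3-OH come from lactol methylenation of bicyclic lactone 9.
3. Rings: the oxolane ring is formed first and the γ-lactone ring directly after it, in one operation, by PdCl2-catalysed alkoxycarbonylation–lactonization of anti-1,3-diol 6. The lactone ring is opened again in steps 7–8.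
4. Diol 6 comes from a β-hydroxy vinyl ketone by Evans–Saksena reduction. Its first stereocenter is set by a ketoreductase-catalysed asymmetric reduction of the achiral β-keto ester 2.

Assumption: the ketoreductase of step 2 is an (R)-selective, NADPH-dependent enzyme picked from a commercial screening panel; silane 21 is not a stock chemical and is made in steps 14 and 15.

## Route

Step 1
Reactants: 1 ethyl 4-chloro-3-oxobutanoate
Product: 2 ethyl 4-[(4-methoxybenzyl)oxy]-3-oxobutanoate
Conditions: 4-MeOC6H4CH2OH, NaH (2.2 equiv), THF, 0 °C → rt; then 1 M HCl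
Reagents that add atoms: 4-methoxybenzyl alcohol, COc1ccc(CO)cc1
Why: Williamson etherification, in which the second equivalent of NaH keeps the β-keto ester as its enolate while the 4-methoxybenzyl alkoxide displaces the primary chloride (SN2).

Step 2
Reactants: 2 ethyl 4-[(4-methoxybenzyl)oxy]-3-oxobutanoate
Product: 3 ethyl (3R)-3-hydroxy-4-[(4-methoxybenzyl)oxy]butanoate
Conditions: ketoreductase (KRED, R-selective), NADP+ (cat.), iPrOH (10 vol %), phosphate buffer pH 7.0, 30 °C
Reagents that add atoms: none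
Why: Biocatalytic asymmetric ketone reduction, in which the ketoreductase delivers hydride from NADPH (recycled by the same enzyme from iPrOH) to one face of the achiral β-keto ester and so sets the first stereocenter (3R) catalytically in high ee.

Step 3
Reactants: 3 ethyl (3R)-3-hydroxy-4-[(4-methoxybenzyl)oxy]butanoate
Product: 4 (3R)-3-hydroxy-N-methoxy-4-[(4-methoxybenzyl)oxy]-N-methylbutanamide
Conditions: MeNH(OMe)·HCl, iPrMgCl, THF, −20 °C → 0 °C; aq. NH4Cl
Reagents that add atoms: N,O-dimethylhydroxylamine hydrochloride, CNOC.Cl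
Why: Weinreb amide formation by aminolysis of the ester with the magnesium amide made in the flask, which does not touch the carbinol center.

Step 4
Reactants: 4 (3R)-3-hydroxy-N-methoxy-4-[(4-methoxybenzyl)oxy]-N-methylbutanamide
Product: 5 (5R)-5-hydroxy-6-[(4-methoxybenzyl)oxy]hex-1-en-3-one
Conditions: CH2=CHMgBr (3.5 equiv), THF, −20 °C → 0 °C; poured into cold 1 M HCl
Reagents that add atoms: vinylmagnesium bromide, C=C[Mg]Br
Why: Grignard addition to a Weinreb amide stops at the stable chelated tetrahedral intermediate, so only the vinyl ketone is released on the acidic inverse quench, which also keeps the liberated amine from adding to the enone.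

Step 5
Reactants: 5 (5R)-5-hydroxy-6-[(4-methoxybenzyl)oxy]hex-1-en-3-one
Product: 6 (2R,4R)-1-[(4-methoxybenzyl)oxy]hex-5-ene-2,4-diol
Conditions: Me4NBH(OAc)3 (5 equiv), MeCN/AcOH (1:1), −30 °C
Reagents that add atoms: none
Why: Evans–Saksena reduction, in which the free hydroxyl exchanges onto boron and hydride is delivered intramolecularly through a chair transition state, giving the 1,3-anti diol (new 4R center) with clean 1,2-reduction of the enone.

Step 6
Reactants: 6 (2R,4R)-1-[(4-methoxybenzyl)oxy]hex-5-ene-2,4-diol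
Product: 9 (3aR,5R,6aR)-5-{[(4-methoxybenzyl)oxy]methyl}tetrahydrofuro[3,2-b]furan-2(3H)-one, via alkylpalladium chloride 7 (not isolated), via acylpalladium chloride 8 (not isolated)
Conditions: PdCl2 (10 mol %), CuCl2 (3 equiv), NaOAc (3 equiv), CO (1 atm), AcOH, rt
Reagents that add atoms: carbon monoxide, [C-]#[O+]
Why: Semmelhack-type intramolecular alkoxycarbonylation–lactonization by divalent palladium, in which 5-exo oxypalladation by the C2 hydroxyl, CO insertion and capture of the acyl by the allylic hydroxyl give the cis-fused lactone, so the new ring center is cis to the 3-oxygen and the anti diol places the C5 substituent cis as well (all-cis oxolane), while CuCl2 reoxidises zerovalent palladium.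

Step 7
Reactants: 9 (3aR,5R,6aR)-5-{[(4-methoxybenzyl)oxy]methyl}tetrahydrofuro[3,2-b]furan-2(3H)-one
Product: 10 (3aR,5R,6aR)-5-{[(4-methoxybenzyl)oxy]methyl}hexahydrofuro[3,2-b]furan-2-ol (mixture of anomers)
Conditions: iBu2AlH (1.1 equiv), CH2Cl2, −78 °C; aq. potassium sodium tartrate
Reagents that add atoms: none
Why: Partial reduction of the γ-lactone stops at the lactol because the tetrahedral aluminium alkoxide survives at −78 °C until work-up.

Step 8
Reactants: 10 (3aR,5R,6aR)-5-{[(4-methoxybenzyl)oxy]methyl}hexahydrofuro[3,2-b]furan-2-ol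
Product: 11 (2R,3R,5R)-5-{[(4-methoxybenzyl)oxy]methyl}-2-(prop-2-en-1-yl)oxolan-3-ol
Conditions: Ph3PCH3Br (3 equiv), KOtBu (2.9 equiv), THF, 0 °C → rt
Reagents that add atoms: methyltriphenylphosphonium bromide, C[P+](c1ccccc1)(c1ccccc1)c1ccccc1.[Br-]
Why: Wittig methylenation of the open hydroxy-aldehyde form of the lactol gives the C2 allyl group and frees the 3-OH without touching any stereocenter.

Step 9
Reactants: 11 (2R,3R,5R)-5-{[(4-methoxybenzyl)oxy]methyl}-2-(prop-2-en-1-yl)oxolan-3-ol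
Product: 12 (2R,3R,5R)-5-{[(4-methoxybenzyl)oxy]methyl}-2-(prop-2-en-1-yl)oxolan-3-yl acetate
Conditions: Ac2O, pyridine, DMAP (cat.), CH2Cl2, rt
Reagents that add atoms: acetic anhydride, CC(=O)OC(C)=O
Why: DMAP-catalysed acylation of the only free hydroxyl installs the acetate of the target.

Step 10
Reactants: 12 (2R,3R,5R)-5-{[(4-methoxybenzyl)oxy]methyl}-2-(prop-2-en-1-yl)oxolan-3-yl acetate
Product: 13 (2R,3R,5R)-5-{[(4-methoxybenzyl)oxy]methyl}-2-[(2E)-4-oxobut-2-en-1-yl]oxolan-3-yl acetate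
Conditions: (E)-crotonaldehyde (5 equiv), second-generation Hoveyda–Grubbs catalyst (5 mol %), CH2Cl2, 40 °C
Reagents that add atoms: (E)-but-2-enal, C/C=C/C=O
Why: Olefin cross-metathesis of an unhindered terminal alkene with an electron-poor partner is selective for the cross product and gives the (E)-enal under thermodynamic control.

Step 11
Reactants: 13 (2R,3R,5R)-5-{[(4-methoxybenzyl)oxy]methyl}-2-[(2E)-4-oxobut-2-en-1-yl]oxolan-3-yl acetate
Product: 14 (2R,3R,5R)-5-{[(4-methoxybenzyl)oxy]methyl}-2-[(2E)-pent-2-en-4-yn-1-yl]oxolan-3-yl acetate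
Conditions: Me3SiCHN2 (1.3 equiv), LiN(iPr)2 (1.25 equiv), THF, −78 °C → 0 °C; water
Reagents that add atoms: (trimethylsilyl)diazomethane, C[Si](C)(C)C=[N+]=[N-]
Why: Colvin homologation, in which lithiated Me3SiCHN2 adds to the aldehyde at −78 °C faster than to the acetate, and Peterson elimination, loss of N2 and a 1,2-hydrogen shift of the alkylidene carbene give the terminal alkyne with the (E)-alkene intact.

Step 12
Reactants: 14 (2R,3R,5R)-5-{[(4-methoxybenzyl)oxy]methyl}-2-[(2E)-pent-2-en-4-yn-1-yl]oxolan-3-yl acetate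
Product: 15 (2R,3R,5R)-5-(hydroxymethyl)-2-[(2E)-pent-2-en-4-yn-1-yl]oxolan-3-yl acetate
Conditions: DDQ (1.3 equiv), CH2Cl2/pH 7 buffer (10:1), 0 °C → rt
Reagents that add atoms: none
Why: Oxidative cleavage of the 4-methoxybenzyl ether by DDQ (hydride abstraction, then hydrolysis of the oxocarbenium ion) leaves acetate, alkene and alkyne untouched.

Step 13
Reactants: 15 (2R,3R,5R)-5-(hydroxymethyl)-2-[(2E)-pent-2-en-4-yn-1-yl]oxolan-3-yl acetate
Product: 16 (2R,3R,5R)-5-formyl-2-[(2E)-pent-2-en-4-yn-1-yl]oxolan-3-yl acetate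
Conditions: Dess–Martin periodinane (1.5 equiv), CH2Cl2, 0 °C → rt; used crude
Reagents that add atoms: none
Why: Dess–Martin oxidation under near-neutral conditions gives the α-alkoxy aldehyde without epimerising C5.

Step 14
Reactants: 17 (chloromethyl)trimethylsilane
Product: 19 (1-chloropropyl)trimethylsilane (racemic), via [chloro(trimethylsilyl)methyl]lithium 18 (not isolated)
Conditions: s-BuLi, TMEDA, THF, −78 °C; then EtI, −78 °C → rt
Reagents that add atoms: iodoethane, CCI
Why: Deprotonation α to silicon and chlorine gives a carbanion that is alkylated by the primary iodide (SN2).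

Step 15
Reactants: 19 (1-chloropropyl)trimethylsilane
Product: 21 3-(trimethylsilyl)pent-1-ene (racemic), via [1-(trimethylsilyl)propyl]magnesium chloride 20 (not isolated)
Conditions: Mg, Et2O, reflux; then CH2=CHBr, PdCl2(dppf) (1 mol %), THF/Et2O, 0 °C → rt
Reagents that add atoms: vinyl bromide, C=CBr
Why: Kumada cross-coupling of the secondary α-silyl Grignard reagent with vinyl bromide, where the wide-bite-angle dppf ligand favours reductive elimination over β-hydride elimination.

Step 16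
Reactants: 16 (2R,3R,5R)-5-formyl-2-[(2E)-pent-2-en-4-yn-1-yl]oxolan-3-yl acetate; 21 3-(trimethylsilyl)pent-1-ene (3 equiv)
Product: 22 (2R,3R,5R)-5-[(1S,3E)-1-hydroxyhex-3-en-1-yl]-2-[(2E)-pent-2-en-4-yn-1-yl]oxolan-3-yl acetate
Conditions: BF3·OEt2 (1.5 equiv), CH2Cl2, −78 °C
Reagents that add atoms: none
Why: Hosomi–Sakurai allylation, in which the allylsilane reacts through an anti SE2' open transition state that shifts the double bond and makes it (E), and adds to the BF3-activated aldehyde under Felkin–Anh (non-chelation) control to give the anti, (1S) alcohol; the stereocenter of racemic 21 is destroyed in the reaction.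

Step 17
Reactants: 22 (2R,3R,5R)-5-[(1S,3E)-1-hydroxyhex-3-en-1-yl]-2-[(2E)-pent-2-en-4-yn-1-yl]oxolan-3-yl acetate
Product: 23 trans-kumausyne, (2R,3R,5R)-5-[(1R,3E)-1-bromohex-3-en-1-yl]-2-[(2E)-pent-2-en-4-yn-1-yl]oxolan-3-yl acetate
Conditions: CBr4, P(n-C8H17)3, toluene, 70 °C
Reagents that add atoms: carbon tetrabromide, BrC(Br)(Br)Br
Why: Appel-type bromination, in which the alkoxyphosphonium ion is displaced by bromide with inversion (SN2), turning the (1S) alcohol into the (1R) bromide.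

## Compound list

1 | ethyl 4-chloro-3-oxobutanoate | CCOC(=O)CC(=O)CCl | starting material
2 | ethyl 4-[(4-methoxybenzyl)oxy]-3-oxobutanoate | CCOC(=O)CC(=O)COCc1ccc(OC)cc1 | intermediate
3 | ethyl (3R)-3-hydroxy-4-[(4-methoxybenzyl)oxy]butanoate | O[C@@H](COCc1ccc(OC)cc1)CC(=O)OCC | intermediate
4 | (3R)-3-hydroxy-N-methoxy-4-[(4-methoxybenzyl)oxy]-N-methylbutanamide | O[C@@H](COCc1ccc(OC)cc1)CC(=O)N(C)OC | intermediate
5 | (5R)-5-hydroxy-6-[(4-methoxybenzyl)oxy]hex-1-en-3-one | O[C@@H](COCc1ccc(OC)cc1)CC(=O)C=C | intermediate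
6 | (2R,4R)-1-[(4-methoxybenzyl)oxy]hex-5-ene-2,4-diol (anti diol) | O[C@@H](COCc1ccc(OC)cc1)C[C@H](C=C)O | intermediate
7 | {[(2S,3R,5R)-3-hydroxy-5-{[(4-methoxybenzyl)oxy]methyl}oxolan-2-yl]methyl}palladium chloride (all ring substituents cis; not isolated) | Cl[Pd]C[C@H]1O[C@@H](COCc2ccc(OC)cc2)C[C@H]1O | intermediate
8 | {[(2R,3R,5R)-3-hydroxy-5-{[(4-methoxybenzyl)oxy]methyl}oxolan-2-yl]acetyl}palladium chloride (not isolated) | Cl[Pd]C(=O)C[C@H]1O[C@@H](COCc2ccc(OC)cc2)C[C@H]1O | intermediate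
9 | (3aR,5R,6aR)-5-{[(4-methoxybenzyl)oxy]methyl}tetrahydrofuro[3,2-b]furan-2(3H)-one (cis-fused) | O=C1C[C@H]2O[C@@H](COCc3ccc(OC)cc3)C[C@H]2O1 | intermediate
10 | (3aR,5R,6aR)-5-{[(4-methoxybenzyl)oxy]methyl}hexahydrofuro[3,2-b]furan-2-ol (anomer mixture) | OC1C[C@H]2O[C@@H](COCc3ccc(OC)cc3)C[C@H]2O1 | intermediate
11 | (2R,3R,5R)-5-{[(4-methoxybenzyl)oxy]methyl}-2-(prop-2-en-1-yl)oxolan-3-ol | C=CC[C@H]1O[C@@H](COCc2ccc(OC)cc2)C[C@H]1O | intermediate
12 | (2R,3R,5R)-5-{[(4-methoxybenzyl)oxy]methyl}-2-(prop-2-en-1-yl)oxolan-3-yl acetate | C=CC[C@H]1O[C@@H](COCc2ccc(OC)cc2)C[C@H]1OC(C)=O | intermediate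
13 | (2R,3R,5R)-5-{[(4-methoxybenzyl)oxy]methyl}-2-[(2E)-4-oxobut-2-en-1-yl]oxolan-3-yl acetate | O=C/C=C/C[C@H]1O[C@@H](COCc2ccc(OC)cc2)C[C@H]1OC(C)=O | intermediate
14 | (2R,3R,5R)-5-{[(4-methoxybenzyl)oxy]methyl}-2-[(2E)-pent-2-en-4-yn-1-yl]oxolan-3-yl acetate | C#C/C=C/C[C@H]1O[C@@H](COCc2ccc(OC)cc2)C[C@H]1OC(C)=O | intermediate
15 | (2R,3R,5R)-5-(hydroxymethyl)-2-[(2E)-pent-2-en-4-yn-1-yl]oxolan-3-yl acetate | C#C/C=C/C[C@H]1O[C@@H](CO)C[C@H]1OC(C)=O | intermediate
16 | (2R,3R,5R)-5-formyl-2-[(2E)-pent-2-en-4-yn-1-yl]oxolan-3-yl acetate | C#C/C=C/C[C@H]1O[C@@H](C=O)C[C@H]1OC(C)=O | intermediate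
17 | (chloromethyl)trimethylsilane | C[Si](C)(C)CCl | starting material
18 | [chloro(trimethylsilyl)methyl]lithium (not isolated) | [Li]C(Cl)[Si](C)(C)C | intermediate
19 | (1-chloropropyl)trimethylsilane (racemic) | CCC(Cl)[Si](C)(C)C | intermediate
20 | [1-(trimethylsilyl)propyl]magnesium chloride (not isolated) | CCC([Mg]Cl)[Si](C)(C)C | intermediate
21 | 3-(trimethylsilyl)pent-1-ene (racemic) | C=CC(CC)[Si](C)(C)C | intermediate
22 | (2R,3R,5R)-5-[(1S,3E)-1-hydroxyhex-3-en-1-yl]-2-[(2E)-pent-2-en-4-yn-1-yl]oxolan-3-yl acetate | C#C/C=C/C[C@H]1O[C@@H]([C@@H](O)C/C=C/CC)C[C@H]1OC(C)=O | intermediate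
23 | trans-kumausyne, (2R,3R,5R)-5-[(1R,3E)-1-bromohex-3-en-1-yl]-2-[(2E)-pent-2-en-4-yn-1-yl]oxolan-3-yl acetate | C#C/C=C/C[C@H]1O[C@@H]([C@H](Br)C/C=C/CC)C[C@H]1OC(C)=O | target

## Count and risks

Total step count: 17. Longest linear sequence: 15 steps (steps 1–13, 16, 17, from compound 1); the silane branch is 2 steps (14, 15).

The three steps most likely to fail:

Step 11 (Colvin homologation of an enal next to an acetate: moderate yields are typical and the lithiated reagent may attack the ester). The fallback sets out from 12 and comes back at 14. The allyl group of 12 is cleaved with OsO4 (2 mol %), NaIO4 and 2,6-lutidine in dioxane/water to the aldehyde (2R,3R,5R)-5-{[(4-methoxybenzyl)oxy]methyl}-2-(2-oxoethyl)oxolan-3-yl acetate F1. A Horner–Wadsworth–Emmons olefination with the anion of diethyl [3-(trimethylsilyl)prop-2-yn-1-yl]phosphonate (LiN(SiMe3)2, THF, −78 °C) then gives the (E)-configured silyl enyne (2R,3R,5R)-5-{[(4-methoxybenzyl)oxy]methyl}-2-[(2E)-5-(trimethylsilyl)pent-2-en-4-yn-1-yl]oxolan-3-yl acetate F2. C-Desilylation with Bu4NF buffered with AcOH (THF, 0 °C) leaves the acetate and gives 14.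

Step 16 (the Felkin preference of an oxolane-2-carbaldehyde under BF3 may be modest). The fallback sets out from 16 and comes back at 22. The addition is run without regard to selectivity, giving 22 mixed with its C1' epimer (2R,3R,5R)-5-[(1R,3E)-1-hydroxyhex-3-en-1-yl]-2-[(2E)-pent-2-en-4-yn-1-yl]oxolan-3-yl acetate F3. The mixture is oxidised with Dess–Martin periodinane to the single ketone (2R,3R,5R)-5-[(3E)-hex-3-enoyl]-2-[(2E)-pent-2-en-4-yn-1-yl]oxolan-3-yl acetate F4. Chelation-controlled reduction with Zn(BH4)2 (Et2O, −78 °C), in which zinc bridges the ring oxygen and the ketone, then gives the anti (1S) alcohol 22.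

Step 17 (the ring oxygen can take part as a neighbouring group, and the homoallylic secondary centre can eliminate). The fallback sets out from 22 and comes back at 23. The alcohol is turned with ClCH2SO2Cl and 2,6-lutidine (CH2Cl2, 0 °C) into the sulfonate (2R,3R,5R)-5-[(1S,3E)-1-{[(chloromethyl)sulfonyl]oxy}hex-3-en-1-yl]-2-[(2E)-pent-2-en-4-yn-1-yl]oxolan-3-yl acetate F5. Displacement with Bu4NBr (THF, 50 °C) proceeds by SN2 with inversion and gives 23.

## Further compounds

F1 | step 11 | (2R,3R,5R)-5-{[(4-methoxybenzyl)oxy]methyl}-2-(2-oxoethyl)oxolan-3-yl acetate | O=CC[C@H]1O[C@@H](COCc2ccc(OC)cc2)C[C@H]1OC(C)=O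
F2 | step 11 | (2R,3R,5R)-5-{[(4-methoxybenzyl)oxy]methyl}-2-[(2E)-5-(trimethylsilyl)pent-2-en-4-yn-1-yl]oxolan-3-yl acetate | C[Si](C)(C)C#C/C=C/C[C@H]1O[C@@H](COCc2ccc(OC)cc2)C[C@H]1OC(C)=O
F3 | step 16 | (2R,3R,5R)-5-[(1R,3E)-1-hydroxyhex-3-en-1-yl]-2-[(2E)-pent-2-en-4-yn-1-yl]oxolan-3-yl acetate | C#C/C=C/C[C@H]1O[C@@H]([C@H](O)C/C=C/CC)C[C@H]1OC(C)=O
F4 | step 16 | (2R,3R,5R)-5-[(3E)-hex-3-enoyl]-2-[(2E)-pent-2-en-4-yn-1-yl]oxolan-3-yl acetate | C#C/C=C/C[C@H]1O[C@@H](C(=O)C/C=C/CC)C[C@H]1OC(C)=O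
F5 | step 17 | (2R,3R,5R)-5-[(1S,3E)-1-{[(chloromethyl)sulfonyl]oxy}hex-3-en-1-yl]-2-[(2E)-pent-2-en-4-yn-1-yl]oxolan-3-yl acetate | C#C/C=C/C[C@H]1O[C@@H]([C@@H](OS(=O)(=O)CCl)C/C=C/CC)C[C@H]1OC(C)=O
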